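**Plan**

1. Retrosynthesis: the saturated chain is traced back at C3 through the 2-enoate and the carbinol to a 3-oxoicosanoate. Its C2–C3 bond is then cut to give a C18 acyl unit (C3–C20) and a two-carbon unit (C1–C2) that already carries the 2-phenylethyl ester.
2. Enabling feature: C1 and C2 are an acetate unit (carboxyl carbon plus its alpha-CH2) attached to the C3 methylene of an unbranched chain. This unit is the decarboxylated form of a malonate half-ester, so C2 can act as the nucleophile. The target has no ring other than the benzene ring bought with the alcohol.
3. Forward: Meldrum's acid and 2-phenylethanol give half-ester 3, and stearic acid gives imidazolide 5. A decarboxylative Claisen condensation joins them at C2–C3 to give beta-keto ester 8. C3 is then deoxygenated in the order ketone, alcohol, 2-enoate, alkane.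
4. Stereochemistry: the target has no stereocentre and no double bond. C3 of 9 and 10 is formed racemic, and the C2=C3 geometry of 11 is removed by hydrogenation.

Key step: step 3

Remark on the chemistry: crude 5 carries one equivalent of imidazole from its formation. This is assumed harmless in step 3, where imidazole is released anyway.

**Step 1**
Reactants: 1 2,2-dimethyl-1,3-dioxane-4,6-dione (Meldrum's acid); 2 2-phenylethanol
Product: 3 3-oxo-3-(2-phenylethoxy)propanoic acid (monophenethyl malonate)
Conditions: PhMe, 105 °C; extraction into aq. NaHCO3, then acidification
Reagents that add atoms: none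
Why: Thermal ring-opening alcoholysis of Meldrum's acid, in which the alcohol adds to one lactone carbonyl and acetone is expelled, should give the malonic half-ester at a temperature below that at which the free acid decarboxylates.

**Step 2**
Reactants: 4 stearic acid (octadecanoic acid)
Product: 5 1-stearoylimidazole (1-(1H-imidazol-1-yl)octadecan-1-one)
Conditions: CDI (1.1 equiv), THF, 23 to 40 °C until gas evolution ends; evaporation, crude solid used
Reagents that add atoms: 1,1'-carbonyldiimidazole (CDI), O=C(n1ccnc1)n1ccnc1
Why: Carboxylic acid activation with CDI proceeds through an acyl imidazole-carboxylic anhydride that collapses with loss of CO2 to the N-acylimidazole, an acyl donor mild enough not to form a ketene with amine bases.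

**Step 3**
Reactants: 3 monophenethyl malonate; 5 1-stearoylimidazole
Product: 8 2-phenylethyl 3-oxoicosanoate, via magnesium malonate enolate 6 (not isolated), via acylmalonic half-ester 7 (not isolated)
Conditions: 3 (1.5 equiv), MgCl2 (1.5 equiv), Et3N (3.2 equiv), THF, 23 °C, 2 h; then 5 in THF, 23 to 45 °C; 1 M HCl work-up
Reagents that add atoms: none
Why: MgCl2 and Et3N convert half-ester 3 into the chelated magnesium enolate-carboxylate 6, whose central carbon attacks the acyl carbon of imidazolide 5 by addition-elimination, expelling imidazolide and forming the C2–C3 bond; the acylmalonate 7, held as a magnesium chelate, then loses CO2 (at the latest on acidic work-up) to give beta-keto ester 8. The closest known reaction type is the Masamune–Claisen condensation of magnesium malonate half-esters with acyl imidazolides, a decarboxylative Claisen reaction that copies the chain-extension step of fatty acid biosynthesis. No ring is closed and no stereocentre is formed. The step needs C-acylation over O-acylation and a single acylation: binding both malonate oxygens to divalent magnesium leaves only the carbon free to attack, and the mono-acylated product is at once a far less nucleophilic chelated 1,3-dicarbonyl enolate that should not take up a second acyl group. The imidazolide is not converted to a ketene by Et3N, and the 2-phenylethyl ester should pass through untouched because no alkoxide is present. Loss of CO2 makes the condensation irreversible, unlike a classical Claisen equilibrium.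

**Step 4**
Reactants: 8 2-phenylethyl 3-oxoicosanoate
Product: 9 2-phenylethyl 3-hydroxyicosanoate (racemic)
Conditions: NaBH4 (1.0 equiv), THF/MeOH 10:1, −10 to 0 °C, 30 min; then sat. aq. NH4Cl
Reagents that add atoms: none
Why: Borohydride reduction should take the ketone well ahead of the ester at low temperature; hydride adds to both faces of the C3 carbonyl without control, so the new C3 stereocentre is racemic, which is of no consequence because it is removed in step 5.

**Step 5**
Reactants: 9 2-phenylethyl 3-hydroxyicosanoate
Product: 11 2-phenylethyl (E)-icos-2-enoate, via 3-mesyloxy ester 10 (not isolated)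
Conditions: MsCl (1.3 equiv), Et3N (2 equiv), CH2Cl2, 0 °C, 1 h; then DBU (2 equiv), 0 to 23 °C
Reagents that add atoms: none
Why: O-sulfonylation followed by base-induced E1cB elimination of the beta-mesyloxy ester (C2–H is acidified by the ester) should give mainly the conjugated E-enoate; any Z or 3-enoate isomer converges on the same product in step 6.

**Step 6**
Reactants: 11 2-phenylethyl (E)-icos-2-enoate
Product: 12 2-phenylethyl icosanoate (phenethyl icosanoate, the target)
Conditions: H2 (1 atm), 10% Pd/C, EtOAc, 23 °C
Reagents that add atoms: none
Why: Heterogeneous catalytic hydrogenation saturates the conjugated C2=C3 bond; the ester oxygen sits on a homobenzylic, not benzylic, carbon, so no C–O hydrogenolysis is expected, and the arene is inert at this pressure and temperature.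

**Compound list**

1 | 2,2-dimethyl-1,3-dioxane-4,6-dione (Meldrum's acid) | CC1(C)OC(=O)CC(=O)O1 | starting material
2 | 2-phenylethanol | OCCc1ccccc1 | starting material
3 | 3-oxo-3-(2-phenylethoxy)propanoic acid (monophenethyl malonate) | OC(=O)CC(=O)OCCc1ccccc1 | intermediate
4 | stearic acid (octadecanoic acid) | CCCCCCCCCCCCCCCCCC(=O)O | starting material
5 | 1-stearoylimidazole (1-(1H-imidazol-1-yl)octadecan-1-one) | CCCCCCCCCCCCCCCCCC(=O)n1ccnc1 | intermediate
6 | magnesium enolate-carboxylate of monophenethyl malonate (chelated magnesium salt of the doubly deprotonated half-ester) | [Mg+2].[O-]C(=O)C=C([O-])OCCc1ccccc1 | intermediate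
7 | 3-oxo-2-[(2-phenylethoxy)carbonyl]icosanoic acid (stearoylmalonic acid mono(2-phenylethyl) ester, present in the flask as its magnesium chelate) | CCCCCCCCCCCCCCCCCC(=O)C(C(=O)O)C(=O)OCCc1ccccc1 | intermediate
8 | 2-phenylethyl 3-oxoicosanoate | CCCCCCCCCCCCCCCCCC(=O)CC(=O)OCCc1ccccc1 | intermediate
9 | 2-phenylethyl 3-hydroxyicosanoate (racemic) | CCCCCCCCCCCCCCCCCC(O)CC(=O)OCCc1ccccc1 | intermediate
10 | 2-phenylethyl 3-(methylsulfonyloxy)icosanoate (racemic) | CCCCCCCCCCCCCCCCCC(OS(C)(=O)=O)CC(=O)OCCc1ccccc1 | intermediate
11 | 2-phenylethyl (E)-icos-2-enoate | CCCCCCCCCCCCCCCCC/C=C/C(=O)OCCc1ccccc1 | intermediate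
12 | 2-phenylethyl icosanoate (phenethyl icosanoate) | CCCCCCCCCCCCCCCCCCCC(=O)OCCc1ccccc1 | target

**Step count and risks**

Total step count: 6. Longest linear sequence: 5 steps (stearic acid 4 through steps 2, 3, 4, 5 and 6; the same length from Meldrum's acid 1 through steps 1, 3, 4, 5 and 6).

The three steps most likely to fail:

Step 3. The acylation may stall, either because the magnesium enolate forms slowly or because traces of water hydrolyse the imidazolide. The half-ester may also lose CO2 before it is acylated, which consumes the nucleophile. The fallback sets out from stearic acid 4 and comes back to the route at 8. Acid 4 is converted with oxalyl chloride and catalytic DMF in CH2Cl2 into stearoyl chloride F1. F1 acylates Meldrum's acid 1 at C5 in CH2Cl2 with pyridine at 0 °C to give 5-(1-hydroxyoctadecylidene)-2,2-dimethyl-1,3-dioxane-4,6-dione F2. Heating F2 with 2-phenylethanol 2 in toluene at about 100 °C should open the ring through an acylketene and, after loss of acetone and CO2, give 8. The same C2–C3 bond is formed by acylation of a malonate equivalent followed by decarboxylation, but the nucleophile is the cyclic malonate and the ester is installed after the carbon–carbon bond.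

Step 4. Reduction may run past the carbinol, because the boron-bound beta-alkoxy ester can be reduced on to the 1,3-diol. The ester alkoxy group may also exchange with methoxide formed from the co-solvent. The fallback sets out from 8 and comes back at target 12, bypassing steps 5 and 6 and using no hydride. Keto ester 8 is treated with ethane-1,2-dithiol and BF3·OEt2 in CH2Cl2 to give 2-phenylethyl 2-(2-heptadecyl-1,3-dithiolan-2-yl)acetate F3. Raney Ni in THF at about 55 °C should then desulfurise F3 directly to the methylene compound 12 (Mozingo reduction).

Step 5. Elimination may be slow or incomplete, and chloride may displace the secondary mesylate, leaving material that step 6 cannot convert. The fallback sets out from 9 and comes back at target 12, bypassing step 6. Alcohol 9 is heated with 1,1'-thiocarbonyldiimidazole and catalytic DMAP in THF at 60 °C to give 2-phenylethyl 3-(1H-imidazole-1-carbothioyloxy)icosanoate F4. Bu3SnH and AIBN in toluene at 100 °C should then cleave the C3–O bond by a radical chain (Barton–McCombie deoxygenation) to give 12.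

**Further compounds**

F1 | step 3 | stearoyl chloride (octadecanoyl chloride) | CCCCCCCCCCCCCCCCCC(=O)Cl
F2 | step 3 | 5-(1-hydroxyoctadecylidene)-2,2-dimethyl-1,3-dioxane-4,6-dione | CCCCCCCCCCCCCCCCCC(O)=C1C(=O)OC(C)(C)OC1=O
F3 | step 4 | 2-phenylethyl 2-(2-heptadecyl-1,3-dithiolan-2-yl)acetate | CCCCCCCCCCCCCCCCCC1(CC(=O)OCCc2ccccc2)SCCS1
F4 | step 5 | 2-phenylethyl 3-(1H-imidazole-1-carbothioyloxy)icosanoate (racemic) | CCCCCCCCCCCCCCCCCC(OC(=S)n1ccnc1)CC(=O)OCCc1ccccc1
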